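## The problem

The target is a 4',7-epoxy-8,3'-neolignan, that is a trans-2-aryl-3-(hydroxymethyl)-2,3-dihydrobenzofuran. Ring B (3,4,5-trimethoxyphenyl) sits on C7 and the C9 hydroxymethyl group on C8. Ring A is joined to this three-carbon chain twice, by the C3'–C8 carbon–carbon bond and by the O4'–C7 ether bond. Ring A also carries the C5' methoxy group and, at C1', an (E)-3-hydroxyprop-1-enyl chain. There are only two stereocentres, C7 (R) and C8 (S), adjacent and trans on the five-membered ring. Trans is the less crowded arrangement, so one centre can set the other and only one needs absolute control from outside. C7 is benzylic and bonded to an aryl ether oxygen, so it can ionise under acid. The side chain is a para-oxygenated cinnamyl alcohol that ionises and oxidises easily, so the late stages must be neutral or basic, non-oxidising and short. The feature that opens the structure is that C8 is bonded to C3', the ring A carbon ortho to O4', while C9 is a terminal carbon bearing oxygen. C8 and C9 can therefore be the vinyl group on the C7 carbinol carbon of an aryl allyl ether. A radical at C3' then finds C8 at the end of a five-atom path (C3', C4', O4', C7, C8), and the primary radical left on C9 can take up oxygen. C7 is then the only stereocentre of the precursor, and it is made together with the O4'–C7 bond.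

## Retrosynthesis

No skeletal bond is cut in the first move; only the oxidation level of C9' changes. Target 12 is traced to methyl enoate 11. An ester is preferred to an aldehyde or to the allylic alcohol as the ring A spectator for the radical step: an aromatic aldehyde would sit in a flask with air and chain-carrying radicals, and a cinnamyl alcohol is acid-labile. The forward reaction only has to be a 1,2-reduction in the presence of the free C9 hydroxyl.

Enoate 11 is cut at C3'–C8 and at C9–O, which leads through hydroperoxide 10 to aryl iodide 8, with stannane 9 as chain carrier and air as the source of oxygen. Cutting O4'–C7 instead would leave a benzylic cation or quinone methide problem without absolute control. Cutting C7–C8 would demand two stereocentres from one intermolecular step. The chosen cut removes the ring, one stereocentre and the C9 oxygen at once, and 8 has a single stereocentre. The forward reaction must close 5-exo before the aryl radical is intercepted, give the trans ring by 1,2-induction from C7, and trap C9 with oxygen before hydrogen transfer.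

Ether 8 is cut at O4'–C7 to the achiral cinnamyl carbonate 4 and phenol 6, used as its lithium aryloxide 7. A branched-selective asymmetric allylic etherification is preferred to a Mitsunobu coupling, which would need an enantiopure branched alcohol made separately. It is also preferred to acid-mediated etherification, which offers no control. Both precursors are flat and achiral. The forward reaction must attack the aryl-bearing allyl terminus, set C7 as R, and leave the aryl iodide and the enoate alone.

Phenol 6 is cut at C7'=C8' to commercial 5-iodovanillin 5 by a Wittig olefination. The olefination is placed before the etherification. The aldehyde then never meets aryloxide formation, the iridium catalyst or oxygen, and the aryloxide is a better nucleophile without a para-formyl group. The synthesis also becomes convergent.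

Carbonate 4 is traced by functional group changes to alcohol 3, ester 2 and commercial (E)-3,4,5-trimethoxycinnamic acid 1. Acid 1 already holds ring B and C7 to C9 in the right order. Nothing more is asked than esterification, 1,2-reduction and acylation.

## Roads not taken

Alternative 1: Both aryl–carbon bonds of the chain, ring B–C7 and C3'–C8, are cut together. The chain shrinks to the (E)-alkenyl pinacol boronate A2, ring B becomes 3,4,5-trimethoxyphenyllithium A3, and ring A becomes bromide A4 (phenol as methoxymethyl ether, aldehyde as dimethyl acetal). In the forward sense A3 adds to boron of A2 to give the ate complex A5. An arylpalladium species from A4 and Pd(OAc)2 with a chiral ferrocenyl bisphosphine of the MandyPhos family adds to the alkene of A5 while ring B shifts from boron to C7. This gives boronate A1 by a stereospecific anti addition.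
- Merits: three simple pieces are joined in one step, and the catalyst controls C8 as well as C7. In this it is better than the chosen plan, which trusts 1,2-induction for C8.
- Weak points: no ring is closed. Oxidation of the C–B bond goes with retention and puts the hydroxyl where the ring oxygen must finally sit. An invertive closure by the freed phenol would therefore give the cis ring. Closure would have to pass through the C7 cation under acid, which spends the C7 configuration and endangers the acetal and silyl ether.
- Further weak points: A2 is a 1,2-disubstituted alkenyl boronate, a class much less willing in this coupling than vinyl boronates. The ring B–C7 bond that is made already exists in every cheap C6–C3 building block.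
- Comparison: about six steps remain after A1, against one after the key step of the chosen plan. The chosen plan forms O4'–C7 together with the C7 stereocentre and uses no protecting group.

Alternative 2: The cut is C8–C9. C9 comes from formaldehyde A8 and the rest is (E)-stilbene A7, with the ring A phenol as an acetate and the formyl group free. A confined chiral imino-imidodiphosphate Brønsted acid would activate A8 for attack by C8 of A7. The charge developing at C7 is quenched through oxygen by a second molecule of A8, giving trans-dioxane A6 with C8 as in the target.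
- Merits: in atom economy and in length of approach this road is better than the chosen one. A7 is one coupling step from simple pieces, C9 is the cheapest C1 unit, and both centres are set by a catalyst.
- Weak points: the asymmetric Prins reaction with such acids is established for terminal aryl alkenes. A 1,2-diaryl alkene would be new and probably slow, since ring B stabilises a benzylic cation only moderately and ring A is deactivated. The free aldehyde of A7 competes with A8 for the acid.
- Further weak points: A6 is not yet the ring system. The dioxane oxygen on C7 must be exchanged for O4'. C7 of A6 has the configuration opposite to the target, so this needs a clean inversion at a benzylic acetal carbon or a cation that relies on the trans preference. The formal carbon on O9 must then be removed.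
- Comparison: the chosen plan sets against this brevity a key step of a known reaction type on its own substrate class and an O4'–C7 bond that is final once made.

Alternative 3: The cut goes through C7–C8 and O4'–C7. Ring A with C8 and C9 becomes ortho-quinone methide A11, released by Cs2CO3 from sulfone A10. Ring B with C7 becomes ylide A13, formed from a chiral sulfonium salt such as A12. The carbanion carbon of A13 adds to C8 of A11 and the phenoxide then displaces the sulfide at C7, closing the dihydrofuran ring of A9 in a formal [4+1] annulation.
- Merits: ring, both stereocentres and the trans relationship come from one step whose mechanism (anti betaine, then backside displacement) enforces trans. This is a firmer basis than the 1,2-induction of the chosen key step. The bromine of A9 is a ready handle for the side chain.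
- Weak points: A11 has hydrogens on C9 next to the exocyclic double bond and can tautomerise by hydrogen shift to oxygen before the ylide arrives. In A10 the silyloxy group is β to the sulfonyl-bearing carbon, so loss of silanolate competes with loss of sulfinate. Asymmetric variants are best documented for ester- and amide-stabilised ylides, so enantioselectivity would rest on a stoichiometric chiral sulfide of uncertain performance.
- Comparison: A10 needs four or five steps of its own and A9 three more. The chosen plan answers the better diastereocontrol of this road with a catalytic source of chirality, a key-step precursor one catalytic step from two achiral pieces, and a thermodynamic correction of C8 held in reserve.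

Key step: step 6

Remark on numbering: neolignan locants are used, C1 to C9 for the ring B unit and primed locants for the ring A unit.

Assumption: the (Ra,Rc,Rc) phosphoramidite is taken to give the R ether 8, by analogy with the sense known for cinnamyl carbonates and aryloxides. If the first run shows the opposite sense, the mirror-image ligand is used and nothing else changes.

Step 1
Reactants: 1 (2E)-3-(3,4,5-trimethoxyphenyl)prop-2-enoic acid
Product: 2 methyl (2E)-3-(3,4,5-trimethoxyphenyl)prop-2-enoate
Conditions: MeOH, H2SO4 (cat.), reflux
Reagents that add atoms: methanol, CO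
Why: Fischer esterification of an unhindered cinnamic acid in excess methanol; the E alkene and the aryl methyl ethers are inert to catalytic acid.

Step 2
Reactants: 2 methyl (2E)-3-(3,4,5-trimethoxyphenyl)prop-2-enoate
Product: 3 (2E)-3-(3,4,5-trimethoxyphenyl)prop-2-en-1-ol
Conditions: i-Bu2AlH (2.5 equiv), CH2Cl2, −78 to 0 °C; aq. potassium sodium tartrate
Reagents that add atoms: none
Why: 1,2-Reduction of an α,β-unsaturated ester by i-Bu2AlH gives the allylic alcohol without touching the conjugated alkene, which LiAlH4 could partly reduce; the E geometry is kept.

Step 3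
Reactants: 3 (2E)-3-(3,4,5-trimethoxyphenyl)prop-2-en-1-ol
Product: 4 methyl (2E)-3-(3,4,5-trimethoxyphenyl)prop-2-en-1-yl carbonate
Conditions: ClCO2Me (1.5 equiv), pyridine (2 equiv), CH2Cl2, 0 °C to rt
Reagents that add atoms: methyl chloroformate, COC(=O)Cl
Why: O-Acylation of a primary allylic alcohol with a chloroformate and pyridine; it installs the leaving group for ionisation by iridium, and its methyl group matches the methyl ester of the coupling partner.

Step 4
Reactants: 5 4-hydroxy-3-iodo-5-methoxybenzaldehyde (5-iodovanillin)
Product: 6 methyl (2E)-3-(4-hydroxy-3-iodo-5-methoxyphenyl)prop-2-enoate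
Conditions: Ph3P=CHCO2Me (1.5 equiv), toluene, 100 °C
Reagents that add atoms: methyl (triphenyl-λ5-phosphanylidene)acetate, COC(=O)C=P(c1ccccc1)(c1ccccc1)c1ccccc1
Why: Wittig olefination with a stabilised ylide tolerates the free phenol and gives the E enoate; heating offsets the partial proton transfer from the acidic phenol to the ylide.

Step 5
Reactants: 6 methyl (2E)-3-(4-hydroxy-3-iodo-5-methoxyphenyl)prop-2-enoate; 4 methyl (2E)-3-(3,4,5-trimethoxyphenyl)prop-2-en-1-yl carbonate
Product: 8 methyl (2E)-3-(3-iodo-5-methoxy-4-{[(1R)-1-(3,4,5-trimethoxyphenyl)prop-2-en-1-yl]oxy}phenyl)prop-2-enoate, via lithium aryloxide 7 (not isolated)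
Conditions: 6 (1.3 equiv), LiN(SiMe3)2 (1.3 equiv), THF, 0 °C; then 4 (1.0 equiv), [Ir(cod)Cl]2 (2 mol %), (Ra,Rc,Rc)-O,O'-(1,1'-binaphthalene-2,2'-diyl) N,N-bis(1-phenylethyl)phosphoramidite (4 mol %), THF, 50 °C
Reagents that add atoms: none
Why: Iridium-catalysed branched-selective asymmetric allylic etherification of a linear cinnamyl carbonate with an aryloxide: the catalyst formed from [Ir(cod)Cl]2 and the phosphoramidite ionises 4, and 7 attacks the aryl-bearing allyl terminus, setting C7 (R) under catalyst control. The iodine and methoxy groups flanking the oxygen block any Claisen shift, the aryl iodide is inert to this catalyst, and the methoxide released matches the methyl ester.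

Step 6
Reactants: 8 methyl (2E)-3-(3-iodo-5-methoxy-4-{[(1R)-1-(3,4,5-trimethoxyphenyl)prop-2-en-1-yl]oxy}phenyl)prop-2-enoate; 9 tributyltin hydride
Product: 11 methyl (2E)-3-[(2R,3S)-3-(hydroxymethyl)-7-methoxy-2-(3,4,5-trimethoxyphenyl)-2,3-dihydro-1-benzofuran-5-yl]prop-2-enoate, via C9 hydroperoxide 10 (not isolated)
Conditions: 9 (2.5 equiv, syringe pump), Et3B (0.3 equiv), dry air (slow stream), toluene (0.01 M), 0 °C; then PPh3 (1.5 equiv), rt
Reagents that add atoms: dioxygen (from air), O=O
Why: Ethyl radicals from Et3B and oxygen start a chain in which the tributylstannyl radical abstracts iodine from 8, the σ-radical at C3' adds to C8 of the vinyl group (C3'–C8), the primary C9 radical combines with dissolved O2, and the peroxyl radical takes hydrogen from 9 to give hydroperoxide 10 and a new stannyl radical; PPh3 then reduces the O–O bond to leave the C9 hydroxyl of 11. The closest known reaction type is the oxygenative tin hydride cyclisation of ortho-iodophenyl allyl ethers to 3-(hydroxymethyl)-2,3-dihydrobenzofurans. The dihydrofuran ring closes in the 5-exo-trig mode, which for an aryl radical with an ortho allyloxy tether is among the fastest radical cyclisations known and far ahead of 6-endo attack at C9. C8 is set by 1,2-induction from C7: in the chair-like transition state the 3,4,5-trimethoxyphenyl group on C7 lies pseudo-equatorial and the forming C9 radical turns away from it, so the 2,3-trans ring (8S) should predominate, and C7, never a radical centre, keeps its R configuration. Cyclisation must outrun capture of the aryl radical by oxygen or stannane, which the intramolecular rate and high dilution secure; oxygen capture at C9 must outrun hydrogen transfer and the slow neophyl-type ring expansion, which slow addition of 9 under a steady stream of air secures. The enoate must stay untouched: stannyl radicals abstract aryl iodine much faster than they add, reversibly, to a β-aryl acrylate, and the ester, unlike an aldehyde, has no weakly bound hydrogen for peroxyl radicals. A minor cis isomer is to be expected and is removed by chromatography or crystallisation.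

Step 7
Reactants: 11 methyl (2E)-3-[(2R,3S)-3-(hydroxymethyl)-7-methoxy-2-(3,4,5-trimethoxyphenyl)-2,3-dihydro-1-benzofuran-5-yl]prop-2-enoate
Product: 12 (2E)-3-[(2R,3S)-3-(hydroxymethyl)-7-methoxy-2-(3,4,5-trimethoxyphenyl)-2,3-dihydro-1-benzofuran-5-yl]prop-2-en-1-ol, the target
Conditions: i-Bu2AlH (4 equiv), CH2Cl2, −78 to −30 °C; aq. potassium sodium tartrate
Reagents that add atoms: none
Why: 1,2-Reduction of the enoate by i-Bu2AlH to the E allylic alcohol; the first equivalent is taken up by the C9 hydroxyl. C7 and C8 are not touched under these conditions, and the neutral tartrate work-up spares the acid-sensitive oxygenated cinnamyl alcohol.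

Compound list

1 | (2E)-3-(3,4,5-trimethoxyphenyl)prop-2-enoic acid ((E)-3,4,5-trimethoxycinnamic acid) | COc1cc(/C=C/C(=O)O)cc(OC)c1OC | starting material
2 | methyl (2E)-3-(3,4,5-trimethoxyphenyl)prop-2-enoate | COC(=O)/C=C/c1cc(OC)c(OC)c(OC)c1 | intermediate
3 | (2E)-3-(3,4,5-trimethoxyphenyl)prop-2-en-1-ol | OC/C=C/c1cc(OC)c(OC)c(OC)c1 | intermediate
4 | methyl (2E)-3-(3,4,5-trimethoxyphenyl)prop-2-en-1-yl carbonate | COC(=O)OC/C=C/c1cc(OC)c(OC)c(OC)c1 | intermediate
5 | 4-hydroxy-3-iodo-5-methoxybenzaldehyde (5-iodovanillin) | COc1cc(C=O)cc(I)c1O | starting material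
6 | methyl (2E)-3-(4-hydroxy-3-iodo-5-methoxyphenyl)prop-2-enoate | COC(=O)/C=C/c1cc(OC)c(O)c(I)c1 | intermediate
7 | lithium 2-iodo-6-methoxy-4-[(1E)-3-methoxy-3-oxoprop-1-en-1-yl]phenolate | [Li+].[O-]c1c(I)cc(/C=C/C(=O)OC)cc1OC | intermediate
8 | methyl (2E)-3-(3-iodo-5-methoxy-4-{[(1R)-1-(3,4,5-trimethoxyphenyl)prop-2-en-1-yl]oxy}phenyl)prop-2-enoate | COc1cc([C@@H](C=C)Oc2c(I)cc(/C=C/C(=O)OC)cc2OC)cc(OC)c1OC | intermediate
9 | tributyltin hydride | CCCC[SnH](CCCC)CCCC | starting material
10 | methyl (2E)-3-[(2R,3S)-3-(hydroperoxymethyl)-7-methoxy-2-(3,4,5-trimethoxyphenyl)-2,3-dihydro-1-benzofuran-5-yl]prop-2-enoate | COc1cc([C@@H]2Oc3c(OC)cc(/C=C/C(=O)OC)cc3[C@H]2COO)cc(OC)c1OC | intermediate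
11 | methyl (2E)-3-[(2R,3S)-3-(hydroxymethyl)-7-methoxy-2-(3,4,5-trimethoxyphenyl)-2,3-dihydro-1-benzofuran-5-yl]prop-2-enoate | COc1cc([C@@H]2Oc3c(OC)cc(/C=C/C(=O)OC)cc3[C@H]2CO)cc(OC)c1OC | intermediate
12 | (2E)-3-[(2R,3S)-3-(hydroxymethyl)-7-methoxy-2-(3,4,5-trimethoxyphenyl)-2,3-dihydro-1-benzofuran-5-yl]prop-2-en-1-ol, (−)-(7R,8S,7'E)-3,4,5,5'-tetramethoxy-4',7-epoxy-8,3'-neolign-7'-ene-9,9'-diol | COc1cc([C@@H]2Oc3c(OC)cc(/C=C/CO)cc3[C@H]2CO)cc(OC)c1OC | target

Total step count: 7. Longest linear sequence: 6 steps (steps 1, 2, 3, 5, 6 and 7, from acid 1).

Steps least certain to work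

Step 6, the key step. The most likely failure is incomplete 1,2-induction. The tether holds two sp2 ring atoms and is nearly flat, so the two chair-like arrangements may differ little in energy and the cis ring may form in more than trace amount. A second risk is hydrogen transfer to C9 before oxygen capture if stannane accumulates; this is a matter of addition rate. The fallback replaces kinetic control of C8 by thermodynamic control. It sets out from 11, taken as the unseparated mixture of C8 epimers, and comes back at 12.
- Oxidation with Dess–Martin periodinane (NaHCO3, CH2Cl2) would give methyl (2E)-3-[(2R,3R)-3-formyl-7-methoxy-2-(3,4,5-trimethoxyphenyl)-2,3-dihydro-1-benzofuran-5-yl]prop-2-enoate F1 together with its cis epimer, methyl (2E)-3-[(2R,3S)-3-formyl-7-methoxy-2-(3,4,5-trimethoxyphenyl)-2,3-dihydro-1-benzofuran-5-yl]prop-2-enoate F2.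
- DBU in CH2Cl2 should equilibrate F2 to the trans aldehyde F1 through the C8 enolate. C7 should not be affected, because ring opening by β-elimination of the aryloxide is the reverse of a disfavoured 5-endo closure.
- i-Bu2AlH then reduces aldehyde and enoate of F1 together to give 12.

Step 5. The most likely failure is slow attack of the hindered, electron-poor aryloxide on the allyl iridium intermediate. The product can then re-ionise and drift toward the linear cinnamyl ether, with loss of enantiomeric purity. The fallback makes the C7–O bond by inversion of a preformed carbinol. It sets out from alcohol 3 and phenol 6 and comes back at 8.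
- Sharpless asymmetric epoxidation of 3 (Ti(OiPr)4, D-(−)-diisopropyl tartrate, t-BuOOH, 4 Å sieves, CH2Cl2, −20 °C) would give [(2R,3R)-3-(3,4,5-trimethoxyphenyl)oxiran-2-yl]methanol F3.
- I2, PPh3 and imidazole would convert it into (2S,3R)-2-(iodomethyl)-3-(3,4,5-trimethoxyphenyl)oxirane F4.
- Zinc dust in ethanol would open the epoxide reductively to (1S)-1-(3,4,5-trimethoxyphenyl)prop-2-en-1-ol F5, with the C7–O bond untouched.
- Mitsunobu coupling of F5 with 6 (PPh3, diisopropyl azodicarboxylate, toluene, 0 °C) should invert C7 and give 8.

Step 4. The most likely failure is stalling by proton transfer from the acidic phenol to the ylide, which leaves an unreactive phosphonium aryloxide ion pair. The fallback sets out from aldehyde 5 and comes back at 6.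
- Knoevenagel–Doebner condensation with malonic acid (pyridine, piperidine cat., 90 °C), which works well on hydroxybenzaldehydes, would give (2E)-3-(4-hydroxy-3-iodo-5-methoxyphenyl)prop-2-enoic acid F6.
- Fischer esterification (MeOH, H2SO4 cat., reflux) then gives 6.

Further compounds

F1 | step 6 | methyl (2E)-3-[(2R,3R)-3-formyl-7-methoxy-2-(3,4,5-trimethoxyphenyl)-2,3-dihydro-1-benzofuran-5-yl]prop-2-enoate | COc1cc([C@@H]2Oc3c(OC)cc(/C=C/C(=O)OC)cc3[C@H]2C=O)cc(OC)c1OC
F2 | step 6 | methyl (2E)-3-[(2R,3S)-3-formyl-7-methoxy-2-(3,4,5-trimethoxyphenyl)-2,3-dihydro-1-benzofuran-5-yl]prop-2-enoate | COc1cc([C@@H]2Oc3c(OC)cc(/C=C/C(=O)OC)cc3[C@@H]2C=O)cc(OC)c1OC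
F3 | step 5 | [(2R,3R)-3-(3,4,5-trimethoxyphenyl)oxiran-2-yl]methanol | OC[C@H]1O[C@@H]1c1cc(OC)c(OC)c(OC)c1
F4 | step 5 | (2S,3R)-2-(iodomethyl)-3-(3,4,5-trimethoxyphenyl)oxirane | IC[C@H]1O[C@@H]1c1cc(OC)c(OC)c(OC)c1
F5 | step 5 | (1S)-1-(3,4,5-trimethoxyphenyl)prop-2-en-1-ol | O[C@@H](C=C)c1cc(OC)c(OC)c(OC)c1
F6 | step 4 | (2E)-3-(4-hydroxy-3-iodo-5-methoxyphenyl)prop-2-enoic acid | OC(=O)/C=C/c1cc(OC)c(O)c(I)c1
A1 | alternative 1 | tert-butyl{[(2S,3R)-2-[5-(dimethoxymethyl)-3-methoxy-2-(methoxymethoxy)phenyl]-3-(4,4,5,5-tetramethyl-1,3,2-dioxaborolan-2-yl)-3-(3,4,5-trimethoxyphenyl)propyl]oxy}dimethylsilane | COc1cc([C@H](B3OC(C)(C)C(C)(C)O3)[C@H](CO[Si](C)(C)C(C)(C)C)c2cc(C(OC)OC)cc(OC)c2OCOC)cc(OC)c1OC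
A2 | alternative 1 | tert-butyldimethyl{[(2E)-3-(4,4,5,5-tetramethyl-1,3,2-dioxaborolan-2-yl)prop-2-en-1-yl]oxy}silane | CC(C)(C)[Si](C)(C)OC/C=C/B1OC(C)(C)C(C)(C)O1
A3 | alternative 1 | (3,4,5-trimethoxyphenyl)lithium | [Li]c1cc(OC)c(OC)c(OC)c1
A4 | alternative 1 | 1-bromo-5-(dimethoxymethyl)-3-methoxy-2-(methoxymethoxy)benzene | COCOc1c(Br)cc(C(OC)OC)cc1OC
A5 | alternative 1 | lithium [(1E)-3-{[tert-butyl(dimethyl)silyl]oxy}prop-1-en-1-yl](2,3-dimethylbutane-2,3-diolato)(3,4,5-trimethoxyphenyl)borate | [Li+].COc1cc(cc(OC)c1OC)[B-]1(OC(C)(C)C(C)(C)O1)/C=C/CO[Si](C)(C)C(C)(C)C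
A6 | alternative 2 | 4-formyl-2-methoxy-6-[(4S,5S)-4-(3,4,5-trimethoxyphenyl)-1,3-dioxan-5-yl]phenyl acetate | COc1cc([C@H]2OCOC[C@@H]2c3cc(C=O)cc(OC)c3OC(C)=O)cc(OC)c1OC
A7 | alternative 2 | 4-formyl-2-methoxy-6-[(E)-2-(3,4,5-trimethoxyphenyl)ethenyl]phenyl acetate | COc1cc(/C=C/c2cc(C=O)cc(OC)c2OC(C)=O)cc(OC)c1OC
A8 | alternative 2 | formaldehyde | C=O
A9 | alternative 3 | tert-butyl{[(2R,3S)-5-bromo-7-methoxy-2-(3,4,5-trimethoxyphenyl)-2,3-dihydro-1-benzofuran-3-yl]methoxy}dimethylsilane | COc1cc([C@@H]2Oc3c(OC)cc(Br)cc3[C@H]2CO[Si](C)(C)C(C)(C)C)cc(OC)c1OC
A10 | alternative 3 | 4-bromo-2-[2-{[tert-butyl(dimethyl)silyl]oxy}-1-(4-methylbenzenesulfonyl)ethyl]-6-methoxyphenol (racemic) | COc1cc(Br)cc(C(CO[Si](C)(C)C(C)(C)C)S(=O)(=O)c2ccc(C)cc2)c1O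
A11 | alternative 3 | 4-bromo-6-(2-{[tert-butyl(dimethyl)silyl]oxy}ethylidene)-2-methoxycyclohexa-2,4-dien-1-one | COC1=CC(Br)=CC(=CCO[Si](C)(C)C(C)(C)C)C1=O
A12 | alternative 3 | (2R,5R)-2,5-dimethyl-1-[(3,4,5-trimethoxyphenyl)methyl]thiolan-1-ium trifluoromethanesulfonate | C[C@@H]1CC[C@@H](C)[S+]1Cc1cc(OC)c(OC)c(OC)c1.[O-]S(=O)(=O)C(F)(F)F
A13 | alternative 3 | [(2R,5R)-2,5-dimethylthiolan-1-ium-1-yl](3,4,5-trimethoxyphenyl)methanide | C[C@@H]1CC[C@@H](C)[S+]1[CH-]c1cc(OC)c(OC)c(OC)c1
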